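(The readings are simulated with constants of no real substance; noise was put on by code.)

The ratio of early rates between amber and green, read as 8.00 from the readings at 0.250 d and 0.500 d, stands above the ratio of their catalyst charges, 4.09, so the rate in these runs climbs faster than the charge.

| setting | green | amber | flask |
|---|---|---|---|
| left-handed substrate | 1.8 M | 1.8 M | 1.8 M |
| right-handed substrate | 1.8 M | 1.8 M | 1.8 M |
| gas | 200 mM (held) | 200 mM (held) | 200 mM (held) |
| free catalyst | 22 mM | 90 mM | 45 mM |
| impurity | 18 mM | 18 mM | 18 mM |
| remark | run made earlier | run made earlier |  |

| run | time / d | left-handed product / % |
|---|---|---|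
| green | 0.167 | 2 |
| green | 0.500 | 6 |
| green | 0.833 | 8 |
| green | 1.25 | 11 |
| green | 1.67 | 13 |
| green | 2.50 | 18 |
| green | 3.00 | 21 |
| amber | 0.250 | 24 |
| amber | 0.333 | 26 |
| amber | 0.500 | 36 |
| amber | 0.833 | 47 |
| amber | 1.25 | 47 |
| amber | 2.08 | 52 |
| amber | 3.00 | 51 |

(standard deviation of a reading: 1.5 percentage points)

- apparent order in free catalyst when 5.0 % of the left-handed substrate and right-handed substrate together are converted (percent change of the rate of making left-handed product for one percent more free catalyst charged)
- factor on the rate of making left-handed product when 5.0 % of the left-handed substrate and right-handed substrate together are converted if free catalyst is charged twice over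

- free catalyst is single-handed; left-handed substrate and right-handed substrate are mirror images of each other, charged as a racemate, each of them at the stated concentration
- what was read earlier has a scatter of 1.5 percentage points, one standard deviation
- at the start none of the gas is in solution
- what is bound to the catalyst counts as converted

My own reckoning takes the impurity, charged in the smaller amount, as the limiting reagent of a one-to-one loss of catalyst, which leaves the working catalyst, the charge of free catalyst minus the charge of impurity, 27.0 mM in the new flask. If the rate follows this quantity, the substrate and gas concentrations, equal in every flask, cancel from the order, whereas c(impurity) does not: at half its stated value the order would be 1.25. At the stated value the order is 1.67 and doubling gives 2.67. For amber over green the balance gives 18.0, above the read ratio, so I take my figures as leaning high.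

The forecast, reasoning that “the 18 mM impurity titrates catalyst”, gives an order of 1.6 and a doubling factor of 2.6, each slightly below mine.

The new flask gives an order of 1.5 and a doubling factor of 2.36.

    free catalyst + left-handed substrate ⇌ catalyst intermediate A (K = 0.730 M⁻¹, k = 330 M⁻¹ h⁻¹)
    free catalyst + right-handed substrate ⇌ catalyst intermediate B (K = 0.200 M⁻¹, k = 47.0 M⁻¹ h⁻¹)
    reagent + catalyst intermediate A → free catalyst + left-handed product (k = 25.0 M⁻¹ h⁻¹)
    reagent + catalyst intermediate B → free catalyst + right-handed product (k = 4.50 M⁻¹ h⁻¹)
    gas ⇌ reagent, rate k5*(csat - [reagent]) (kL = 6.00 h⁻¹)
    free catalyst + impurity → spent catalyst (k = 79.0 M⁻¹ h⁻¹)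

In the new flask, free catalyst has a half-life of 0.0203 d against the impurity as charged, shorter than the 0.0945 d taken to reach the asked conversion. At 0.250 d the impurity stands at 0.362 % of its charge and spent catalyst at 39.9 % of the catalyst charged, where the balance gives 40.0 %. The flask charged twice over holds 2.67 times the working catalyst of the new flask, and its simulated factor on the rate is 2.36.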